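The data are simulated on assumed constants, noise included.

At early times, watch the solid substrate: in the earlier runs it falls from the first reading, while in the dusk run product reads 2% at 15.0 min.

| setting | dusk | summer | spring | flask |
|---|---|---|---|---|
| solid substrate | 1.4 M | 2.2 M | 1 M | 1.0 M |
| coupling partner | 2 M | 2 M | 3 M | 2.00 M |
| remark | run made earlier | run made earlier | run made earlier |  |
| time |  |  |  | 1.5 h |

| run | time / min | product / % | solid substrate / % |
|---|---|---|---|
| dusk | 15.0 | 2 | 95 |
| dusk | 25.0 | 6 | 91 |
| dusk | 40.0 | 8 | 86 |
| dusk | 50.0 | 11 | 85 |
| summer | 6.00 | 2 | 101 |
| summer | 20.0 | 5 | 96 |
| summer | 40.0 | 2 | 90 |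
| summer | 50.0 | 4 | 89 |
| spring | 15.0 | 3 | 91 |
| spring | 25.0 | 8 | 87 |
| spring | 40.0 | 16 | 80 |
| spring | 50.0 | 17 | 72 |

(standard deviation of a reading: 1.5 percentage points)

- given per volume of solution although it is solid: solid substrate
- the numbers in the tables scatter with a standard deviation of 1.5 percentage points
- on the list of suspects stand: solid substrate <-> dissolved substrate; dissolved substrate + coupling partner <-> product
- at the start none of the solid substrate is in solution

- the product standing at 1.5 h, as a percentage of the solid substrate charged
- the change that raises the amount of product at 1.5 h, in percent of the solid substrate charged most ("none" if none brings more than 2 percentage points) (grey / violet / ochre / none)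
- amount of product at 1.5 h, in percent of the solid substrate charged, after grey

- grey: doubling the amount of coupling partner, all else as stated
- violet: doubling the dissolution coefficient of the solid substrate, all else as stated
- ochre: doubling the solubility of the solid substrate, all else as stated

The dusk and summer runs have the flask's 2.00 M of coupling partner, so take their last rows. Together they lost 0.452 M of solid substrate, which is an average slope r = 0.00452 M min⁻¹. Of that loss, φ = 53.5% reads as product; φ, product formed per solid substrate lost, is the product share. The rest is dissolved substrate, a ratio of product to dissolved substrate of o = 1.15. If coupling is a fast equilibrium, o grows in step with coupling partner. That gives a share of 63.3% at the spring run's 3 M, and spring reads 60.7%.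

So I draw product as a line of slope φr from zero, taking dissolving as the rate-limiting step. The line gives 2.59% at 15.0 min in dusk, within the scatter of 1.5 percentage points of the reading of 2%, so this reading shows no lag. At this slope the flask's solid substrate lasts 3.69 h, longer than the 1.5 h asked, so no knee from its end falls inside the run. On this line the flask loses 0.407 M of solid substrate, and I reckon 21.8% product. If coupling is a fast equilibrium, grey doubles o, so on the same line the share becomes 69.7% and product 28.4%, a gain of 6.6 points. Violet and ochre each double r at the start, which adds 22 points on this line, more than grey, and ochre also raises the level the dissolved substrate fills towards, so I choose ochre.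

The forecast says 31% (25% to 37%), ochre, and 37% after grey (30% to 45%), holding that “the reaction is dissolution-limited”, and both its figures stand above mine.

The flask gives 21.4%, ochre as the best change (gain 19 points, against 9.9 points for violet and 9.5 points for grey), and 30.9% after grey.

    solid substrate ⇌ dissolved substrate, rate k1*(cs1 - [dissolved substrate]) while solid is left; crystals form when [dissolved substrate] > cs1 (solubility = 0.340 M, k = 0.0170 min⁻¹)
    dissolved substrate + coupling partner ⇌ product (K = 0.730 M⁻¹, k = 0.460 M⁻¹ min⁻¹)

Throughout the flask's 1.5 h the solid substrate dissolved, down to 62.0%, while the coupling step ran alongside and coupling partner fell to 89.3% of its charge. Dissolved substrate and product rose together, to 16.6% and 21.4% at 1.50 h, a share of 56.3% in this flask, where the scattered readings of the earlier runs gave φ = 53.5%. With 2.5 M charged, the same r and φ give 8.71%, and that neighbour flask held 8.56% product at 1.50 h.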